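**Plan**

- Cuts: the two ester C–O bonds (back to the C40 diol and α-linolenic acid), then C11=C12 and C11'=C12' (two Wittig reactions on a C10 dialdehyde), C7'=C8' (sulfone alkylation and sulfinate elimination), C6–C7 (Stille coupling) and, in ring ε, the C1'–C6' bond.
- Forward: an acyclic C10 sulfone is closed to ring ε first, and the chain then grows C10 → C15 → C25. Ring β comes ready-made from a hydroxy ketone, is extended to its C15 phosphonium salt and joined last. Desilylation and double esterification finish the route.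
- Enabling feature: in ring ε the quaternary C1' is bonded to the stereogenic C6', the double bond lies at C4'=C5' and the C3' oxygen is 1,4 to C6'. This is the pattern left when a 3,7-dimethylocta-2,7-dienyl chain closes through a C1' cation, with the oxygen only homoallylic to the protonated terminus.
- Stereochemistry: C3' from (R)-epichlorohydrin; C6' by 1,4-induction from C3' in the chair-like closure; C3 from (4R,6R)-4-hydroxy-2,2,6-trimethylcyclohexanone. The E alkenes come from syn-carboalumination, elimination, Stille coupling with retention and thermally equilibrated Wittig products. The six Z alkenes arrive with α-linolenic acid.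

Key step: step 6

Assumption: ketone 26 is taken as a purchasable chiral building block, and the Z isomers formed at the two Wittig-derived double bonds are taken to equilibrate to E on heating, as is usual for such polyenes.

**Route**

Step 1
Reactants: 1 (R)-epichlorohydrin; 2 isopropenylmagnesium bromide (CH2=C(CH3)MgBr)
Product: 3 (2R)-1-chloro-4-methylpent-4-en-2-ol
Conditions: CuI (10 mol %), THF, −40 → −20 °C; aq. NH4Cl
Reagents that add atoms: none
Why: Copper-catalysed Grignard opening of the epoxide at its unsubstituted carbon should outrun displacement of chloride, so the stereocentre of 1 is carried over untouched.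

Step 2
Reactants: 3 (2R)-1-chloro-4-methylpent-4-en-2-ol; 4 lithium acetylide–ethylenediamine complex (LiC≡CH·H2NCH2CH2NH2)
Product: 6 (4R)-2-methylhept-1-en-6-yn-4-ol, via epoxide 5 (not isolated)
Conditions: 4 (2.5 equiv), DMSO, 0 °C → rt; aq. NH4Cl
Reagents that add atoms: none
Why: The first equivalent of acetylide closes the chlorohydrin to the epoxide (Williamson-type closure, C–O bond at the stereocentre not broken) and the second opens it at the terminal carbon by SN2, so the configuration is retained.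

Step 3
Reactants: 6 (4R)-2-methylhept-1-en-6-yn-4-ol
Product: 7 tert-butyl{[(4R)-2-methylhept-1-en-6-yn-4-yl]oxy}diphenylsilane
Conditions: t-BuPh2SiCl, imidazole, DMF, rt
Reagents that add atoms: tert-butyl(chloro)diphenylsilane CC(C)(C)[Si](Cl)(c1ccccc1)c1ccccc1
Why: Imidazole-mediated silylation of a secondary alcohol installs the bulky ether that later anchors the chair of the ring closure.

Step 4
Reactants: 7 tert-butyl{[(4R)-2-methylhept-1-en-6-yn-4-yl]oxy}diphenylsilane
Product: 10 (2E,5R)-5-(tert-butyldiphenylsilyloxy)-3,7-dimethylocta-2,7-dien-1-ol, via alkenylalane 8 (not isolated), via lithium alkenylaluminate 9 (not isolated)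
Conditions: AlMe3, Cp2ZrCl2 (0.25 equiv), CH2Cl2, 0 °C → rt; then n-BuLi, THF, −78 °C; (CH2O)n, −78 °C → rt; aq. KNaC4H4O6 (tartrate)
Reagents that add atoms: trimethylaluminium C[Al](C)C; paraformaldehyde (CH2O units) C=O
Why: Negishi carboalumination adds methyl and aluminium syn across the terminal alkyne with aluminium on the terminal carbon, and hydroxymethylation of the derived aluminate with formaldehyde proceeds with retention, which fixes the 2E geometry while the isolated 1,1-disubstituted alkene stays inert.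

Step 5
Reactants: 10 (2E,5R)-5-(tert-butyldiphenylsilyloxy)-3,7-dimethylocta-2,7-dien-1-ol; 11 sodium benzenesulfinate (PhSO2Na)
Product: 13 (2E,5R)-5-(tert-butyldiphenylsilyloxy)-3,7-dimethylocta-2,7-dien-1-yl phenyl sulfone, via allylic bromide 12 (not isolated)
Conditions: CBr4, PPh3, CH2Cl2, 0 °C; then PhSO2Na, DMF, rt
Reagents that add atoms: none
Why: Appel bromination of the primary allylic alcohol under neutral conditions, followed by SN2 S-alkylation of the sulfinate in DMF, should give the allylic sulfone without touching alkene geometry or the stereocentre.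

Step 6
Reactants: 13 (2E,5R)-5-(tert-butyldiphenylsilyloxy)-3,7-dimethylocta-2,7-dien-1-yl phenyl sulfone
Product: 14 [(1R,4R)-4-(tert-butyldiphenylsilyloxy)-2,6,6-trimethylcyclohex-2-en-1-yl]methyl phenyl sulfone
Conditions: SnCl4, 2,6-dimethylphenol, toluene, −78 °C; aq. NaHCO3
Reagents that add atoms: none
Why: The SnCl4–phenol complex is a strong Brønsted acid with a non-nucleophilic counter-ion that should protonate the isolated 1,1-disubstituted alkene at its CH2 terminus rather than the alkene deactivated by the sulfonylmethyl group; the tertiary C1' cation is then captured by C6' of the (E)-trisubstituted alkene to form the C1'–C6' bond, and the resulting tertiary C5' cation loses H-4'. The closest known reaction type is the acid-promoted cation–olefin cyclisation of geranyl aryl sulfones to α-cyclogeranyl sulfones, a relative of the pseudoionone-to-α-ionone closure. Ring ε closes in the 6-endo mode through a chair-like transition state. The new C6' centre is controlled by C3': the bulky silyloxy group stays equatorial to avoid a syn-axial clash with a C1' methyl group, and the E geometry places the sulfonylmethyl arm equatorial as well, so the two substituents end up 1,4-trans, that is (1R,4R). The step needs site-selective protonation without ionisation of the C–O bond, which the homoallylic (not allylic) position of the oxygen and the low temperature should secure, and it needs kinetic loss of the unhindered axial H-4' instead of H-6', which is shielded by the quaternary C1' and the sulfonylmethyl arm. The hindered, weakly basic silyl ether is not expected to trap either cation.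

Step 7
Reactants: 14 [(1R,4R)-4-(tert-butyldiphenylsilyloxy)-2,6,6-trimethylcyclohex-2-en-1-yl]methyl phenyl sulfone; 15 ethyl (2E)-4-bromo-3-methylbut-2-enoate
Product: 17 ethyl (2E)-5-[(1R,4R)-4-(tert-butyldiphenylsilyloxy)-2,6,6-trimethylcyclohex-2-en-1-yl]-3-methyl-5-(phenylsulfonyl)pent-2-enoate (both C5 epimers), via lithiated sulfone 16 (not isolated)
Conditions: n-BuLi, THF, −78 °C; then 15, −78 → −40 °C; aq. NH4Cl
Reagents that add atoms: none
Why: Julia-type alkylation of the α-sulfonyl carbanion with the primary allylic bromide by SN2, the β,β-disubstitution of the enoate disfavouring conjugate addition; the new sulfonyl-bearing centre is not controlled and is erased in step 8.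

Step 8
Reactants: 17 ethyl (2E)-5-[(1R,4R)-4-(tert-butyldiphenylsilyloxy)-2,6,6-trimethylcyclohex-2-en-1-yl]-3-methyl-5-(phenylsulfonyl)pent-2-enoate
Product: 18 ethyl (2E,4E)-5-[(1R,4R)-4-(tert-butyldiphenylsilyloxy)-2,6,6-trimethylcyclohex-2-en-1-yl]-3-methylpenta-2,4-dienoate
Conditions: NaOEt, EtOH/THF, 0 °C → rt
Reagents that add atoms: none
Why: Vinylogous E1cB elimination, in which ethoxide removes a γ-proton of the enoate (C8') and the dienolate expels benzenesulfinate from C7' to give the conjugated (E)-C7'=C8' bond, while the far less acidic H-6' should stay in place.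

Step 9
Reactants: 18 ethyl (2E,4E)-5-[(1R,4R)-4-(tert-butyldiphenylsilyloxy)-2,6,6-trimethylcyclohex-2-en-1-yl]-3-methylpenta-2,4-dienoate
Product: 19 (2E,4E)-5-[(1R,4R)-4-(tert-butyldiphenylsilyloxy)-2,6,6-trimethylcyclohex-2-en-1-yl]-3-methylpenta-2,4-dien-1-ol
Conditions: i-Bu2AlH, CH2Cl2, −78 °C; aq. KNaC4H4O6 (tartrate)
Reagents that add atoms: none
Why: 1,2-Reduction of the conjugated ester by the aluminium hydride gives the allylic alcohol and leaves the silyl ether and the alkenes alone.

Step 10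
Reactants: 19 (2E,4E)-5-[(1R,4R)-4-(tert-butyldiphenylsilyloxy)-2,6,6-trimethylcyclohex-2-en-1-yl]-3-methylpenta-2,4-dien-1-ol
Product: 20 [(2E,4E)-5-[(1R,4R)-4-(tert-butyldiphenylsilyloxy)-2,6,6-trimethylcyclohex-2-en-1-yl]-3-methylpenta-2,4-dien-1-yl]triphenylphosphonium bromide
Conditions: PPh3·HBr, MeOH/CH2Cl2, 0 °C → rt
Reagents that add atoms: triphenylphosphine hydrobromide [Br-].c1ccccc1[PH+](c1ccccc1)c1ccccc1
Why: Phosphonium salt formation from a dienyl alcohol through the delocalised allylic cation, captured by the phosphine at the primary terminus, under an acid weak enough for the silyl ether to survive.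

Step 11
Reactants: 20 [(2E,4E)-5-[(1R,4R)-4-(tert-butyldiphenylsilyloxy)-2,6,6-trimethylcyclohex-2-en-1-yl]-3-methylpenta-2,4-dien-1-yl]triphenylphosphonium bromide; 21 (2E,4E,6E)-2,7-dimethylocta-2,4,6-trienedial
Product: 23 (2E,4E,6E,8E,10E,12E)-13-[(1R,4R)-4-(tert-butyldiphenylsilyloxy)-2,6,6-trimethylcyclohex-2-en-1-yl]-2,7,11-trimethyltrideca-2,4,6,8,10,12-hexaenal, via ylide 22 (not isolated)
Conditions: 21 (3 equiv), NaOMe, MeOH/CH2Cl2, 0 °C → rt; then heptane, 80 °C
Reagents that add atoms: none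
Why: Wittig olefination of one formyl group of the symmetrical dialdehyde, held in excess to favour mono-reaction, forms C11'=C12', and heating should equilibrate the new disubstituted double bond to E.

Step 12
Reactants: 24 (2E)-3-methylpent-2-en-4-yn-1-ol
Product: 25 (2E,4E)-3-methyl-5-(tributylstannyl)penta-2,4-dien-1-ol
Conditions: Bu3SnH, PdCl2(PPh3)2 (2 mol %), THF, 0 °C
Reagents that add atoms: tributyltin hydride CCCC[SnH](CCCC)CCCC
Why: Palladium-catalysed syn-hydrostannylation of the terminal alkyne places tin on the terminal carbon and so gives the (E)-alkenylstannane.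

Step 13
Reactants: 26 (4R,6R)-4-hydroxy-2,2,6-trimethylcyclohexan-1-one
Product: 27 (4R,6R)-4-(tert-butyldiphenylsilyloxy)-2,2,6-trimethylcyclohexan-1-one
Conditions: t-BuPh2SiCl, imidazole, DMF, rt
Reagents that add atoms: tert-butyl(chloro)diphenylsilane CC(C)(C)[Si](Cl)(c1ccccc1)c1ccccc1
Why: Imidazole-mediated silylation of the secondary alcohol, chosen so that both ring oxygens carry the same group and fall in one final deprotection.

Step 14
Reactants: 27 (4R,6R)-4-(tert-butyldiphenylsilyloxy)-2,2,6-trimethylcyclohexan-1-one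
Product: 29 (4R)-4-(tert-butyldiphenylsilyloxy)-2,6,6-trimethylcyclohex-1-en-1-yl trifluoromethanesulfonate, via lithium enolate 28 (not isolated)
Conditions: LiN(i-Pr)2, THF, −78 → 0 °C; then PhNTf2, 0 °C → rt; aq. NH4Cl
Reagents that add atoms: N-phenylbis(trifluoromethanesulfonimide) O=S(=O)(N(c1ccccc1)S(=O)(=O)C(F)(F)F)C(F)(F)F
Why: Only C6 carries an α-hydrogen, so enolisation is regiodefined and O-triflation gives the tetrasubstituted enol triflate; the C6 centre is deliberately erased while C4 is untouched.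

Step 15
Reactants: 29 (4R)-4-(tert-butyldiphenylsilyloxy)-2,6,6-trimethylcyclohex-1-en-1-yl trifluoromethanesulfonate; 25 (2E,4E)-3-methyl-5-(tributylstannyl)penta-2,4-dien-1-ol
Product: 30 (2E,4E)-5-[(4R)-4-(tert-butyldiphenylsilyloxy)-2,6,6-trimethylcyclohex-1-en-1-yl]-3-methylpenta-2,4-dien-1-ol
Conditions: Pd2(dba)3 (cat.), AsPh3, LiCl, NMP, 50 °C
Reagents that add atoms: none
Why: Stille coupling of an alkenyl triflate with an alkenylstannane forms C6–C7 with retention of both alkene geometries, the arsine ligand and chloride in a polar solvent speeding transmetalation at the hindered centre.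

Step 16
Reactants: 30 (2E,4E)-5-[(4R)-4-(tert-butyldiphenylsilyloxy)-2,6,6-trimethylcyclohex-1-en-1-yl]-3-methylpenta-2,4-dien-1-ol
Product: 31 [(2E,4E)-5-[(4R)-4-(tert-butyldiphenylsilyloxy)-2,6,6-trimethylcyclohex-1-en-1-yl]-3-methylpenta-2,4-dien-1-yl]triphenylphosphonium bromide
Conditions: PPh3·HBr, MeOH/CH2Cl2, 0 °C → rt
Reagents that add atoms: triphenylphosphine hydrobromide [Br-].c1ccccc1[PH+](c1ccccc1)c1ccccc1
Why: Phosphonium salt formation through the delocalised allylic cation, as in step 10, with the phosphine entering at the primary carbon.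

Step 17
Reactants: 23 (2E,4E,6E,8E,10E,12E)-13-[(1R,4R)-4-(tert-butyldiphenylsilyloxy)-2,6,6-trimethylcyclohex-2-en-1-yl]-2,7,11-trimethyltrideca-2,4,6,8,10,12-hexaenal; 31 [(2E,4E)-5-[(4R)-4-(tert-butyldiphenylsilyloxy)-2,6,6-trimethylcyclohex-1-en-1-yl]-3-methylpenta-2,4-dien-1-yl]triphenylphosphonium bromide
Product: 33 (3R,3'R,6'R)-3,3'-bis(tert-butyldiphenylsilyloxy)-β,ε-carotene, via ylide 32 (not isolated)
Conditions: NaOMe, MeOH/CH2Cl2, rt; then heptane, reflux
Reagents that add atoms: none
Why: Wittig olefination of the C25 aldehyde with the C15 ylide forms C11=C12 and completes the C40 chain, and heating should bring the polyene to the all-E form.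

Step 18
Reactants: 33 (3R,3'R,6'R)-3,3'-bis(tert-butyldiphenylsilyloxy)-β,ε-carotene
Product: 34 (3R,3'R,6'R)-β,ε-carotene-3,3'-diol (lutein)
Conditions: Bu4NF, THF, rt → 40 °C; aq. NH4Cl
Reagents that add atoms: none
Why: Fluoride cleavage of both silyl ethers under non-acidic conditions spares the acid-sensitive allylic C3' alcohol and the polyene.

Step 19
Reactants: 34 (3R,3'R,6'R)-β,ε-carotene-3,3'-diol; 35 (9Z,12Z,15Z)-octadeca-9,12,15-trienoic acid (α-linolenic acid)
Product: 36 (3R,3'R,6'R)-β,ε-carotene-3,3'-diyl bis[(9Z,12Z,15Z)-octadeca-9,12,15-trienoate]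
Conditions: 35 (2.5 equiv), DCC, DMAP (cat.), CH2Cl2, 0 °C → rt, dark, Ar
Reagents that add atoms: none
Why: Steglich esterification acylates both secondary alcohols through the acylpyridinium ion without generating acid, so the allylic C3' oxygen is not ionised and the skipped Z-triene of the acid is left alone.

**Compound list**

1 | (R)-epichlorohydrin | ClC[C@H]1CO1 | starting material
2 | isopropenylmagnesium bromide | CC(=C)[Mg]Br | starting material
3 | (2R)-1-chloro-4-methylpent-4-en-2-ol | ClC[C@H](O)CC(C)=C | intermediate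
4 | lithium acetylide–ethylenediamine complex | [Li]C#C.NCCN | starting material
5 | (2R)-2-(2-methylprop-2-en-1-yl)oxirane (epoxide) | C=C(C)C[C@@H]1CO1 | intermediate
6 | (4R)-2-methylhept-1-en-6-yn-4-ol | C=C(C)C[C@@H](O)CC#C | intermediate
7 | tert-butyl{[(4R)-2-methylhept-1-en-6-yn-4-yl]oxy}diphenylsilane | C=C(C)C[C@@H](O[Si](c1ccccc1)(c1ccccc1)C(C)(C)C)CC#C | intermediate
8 | [(1E,4R)-4-(tert-butyldiphenylsilyloxy)-2,6-dimethylhepta-1,6-dien-1-yl]dimethylalane (alkenylalane) | C[Al](C)/C=C(\C)C[C@H](O[Si](c1ccccc1)(c1ccccc1)C(C)(C)C)CC(C)=C | intermediate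
9 | lithium butyl[(1E,4R)-4-(tert-butyldiphenylsilyloxy)-2,6-dimethylhepta-1,6-dien-1-yl]dimethylaluminate (lithium alkenylaluminate) | [Li+].CCCC[Al-](C)(C)/C=C(\C)C[C@H](O[Si](c1ccccc1)(c1ccccc1)C(C)(C)C)CC(C)=C | intermediate
10 | (2E,5R)-5-(tert-butyldiphenylsilyloxy)-3,7-dimethylocta-2,7-dien-1-ol | OC/C=C(\C)C[C@H](O[Si](c1ccccc1)(c1ccccc1)C(C)(C)C)CC(C)=C | intermediate
11 | sodium benzenesulfinate | [Na+].[O-]S(=O)c1ccccc1 | starting material
12 | {[(4R,6E)-8-bromo-2,6-dimethylocta-1,6-dien-4-yl]oxy}(tert-butyl)diphenylsilane (allylic bromide) | BrC/C=C(\C)C[C@H](O[Si](c1ccccc1)(c1ccccc1)C(C)(C)C)CC(C)=C | intermediate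
13 | (2E,5R)-5-(tert-butyldiphenylsilyloxy)-3,7-dimethylocta-2,7-dien-1-yl phenyl sulfone | O=S(=O)(C/C=C(C)/C[C@H](O[Si](c1ccccc1)(c1ccccc1)C(C)(C)C)CC(C)=C)c1ccccc1 | intermediate
14 | [(1R,4R)-4-(tert-butyldiphenylsilyloxy)-2,6,6-trimethylcyclohex-2-en-1-yl]methyl phenyl sulfone | O=S(=O)(C[C@H]1C(C)=C[C@H](O[Si](c2ccccc2)(c2ccccc2)C(C)(C)C)CC1(C)C)c1ccccc1 | intermediate
15 | ethyl (2E)-4-bromo-3-methylbut-2-enoate | CCOC(=O)/C=C(\C)CBr | starting material
16 | α-lithio derivative of sulfone 14 (lithiated sulfone) | [Li]C([C@H]1C(C)=C[C@H](O[Si](c2ccccc2)(c2ccccc2)C(C)(C)C)CC1(C)C)S(=O)(=O)c1ccccc1 | intermediate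
17 | ethyl (2E)-5-[(1R,4R)-4-(tert-butyldiphenylsilyloxy)-2,6,6-trimethylcyclohex-2-en-1-yl]-3-methyl-5-(phenylsulfonyl)pent-2-enoate | CCOC(=O)/C=C(\C)CC([C@H]1C(C)=C[C@H](O[Si](c2ccccc2)(c2ccccc2)C(C)(C)C)CC1(C)C)S(=O)(=O)c1ccccc1 | intermediate
18 | ethyl (2E,4E)-5-[(1R,4R)-4-(tert-butyldiphenylsilyloxy)-2,6,6-trimethylcyclohex-2-en-1-yl]-3-methylpenta-2,4-dienoate | CCOC(=O)/C=C(C)/C=C/[C@H]1C(C)=C[C@H](O[Si](c2ccccc2)(c2ccccc2)C(C)(C)C)CC1(C)C | intermediate
19 | (2E,4E)-5-[(1R,4R)-4-(tert-butyldiphenylsilyloxy)-2,6,6-trimethylcyclohex-2-en-1-yl]-3-methylpenta-2,4-dien-1-ol | OC/C=C(C)/C=C/[C@H]1C(C)=C[C@H](O[Si](c2ccccc2)(c2ccccc2)C(C)(C)C)CC1(C)C | intermediate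
20 | [(2E,4E)-5-[(1R,4R)-4-(tert-butyldiphenylsilyloxy)-2,6,6-trimethylcyclohex-2-en-1-yl]-3-methylpenta-2,4-dien-1-yl]triphenylphosphonium bromide | [Br-].c1ccccc1[P+](c1ccccc1)(c1ccccc1)C/C=C(C)/C=C/[C@H]1C(C)=C[C@H](O[Si](c2ccccc2)(c2ccccc2)C(C)(C)C)CC1(C)C | intermediate
21 | (2E,4E,6E)-2,7-dimethylocta-2,4,6-trienedial | O=C/C(C)=C/C=C/C=C(C)/C=O | starting material
22 | ylide of phosphonium salt 20 | c1ccccc1P(c1ccccc1)(c1ccccc1)=C/C=C(C)/C=C/[C@H]1C(C)=C[C@H](O[Si](c2ccccc2)(c2ccccc2)C(C)(C)C)CC1(C)C | intermediate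
23 | (2E,4E,6E,8E,10E,12E)-13-[(1R,4R)-4-(tert-butyldiphenylsilyloxy)-2,6,6-trimethylcyclohex-2-en-1-yl]-2,7,11-trimethyltrideca-2,4,6,8,10,12-hexaenal | O=C/C(C)=C/C=C/C=C(C)/C=C/C=C(C)/C=C/[C@H]1C(C)=C[C@H](O[Si](c2ccccc2)(c2ccccc2)C(C)(C)C)CC1(C)C | intermediate
24 | (2E)-3-methylpent-2-en-4-yn-1-ol | OC/C=C(C)/C#C | starting material
25 | (2E,4E)-3-methyl-5-(tributylstannyl)penta-2,4-dien-1-ol | OC/C=C(C)/C=C/[Sn](CCCC)(CCCC)CCCC | intermediate
26 | (4R,6R)-4-hydroxy-2,2,6-trimethylcyclohexan-1-one | O=C1C(C)(C)C[C@H](O)C[C@H]1C | starting material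
27 | (4R,6R)-4-(tert-butyldiphenylsilyloxy)-2,2,6-trimethylcyclohexan-1-one | O=C1C(C)(C)C[C@H](O[Si](c2ccccc2)(c2ccccc2)C(C)(C)C)C[C@H]1C | intermediate
28 | lithium (4R)-4-(tert-butyldiphenylsilyloxy)-2,6,6-trimethylcyclohex-1-en-1-olate (lithium enolate) | [Li]OC1=C(C)C[C@@H](O[Si](c2ccccc2)(c2ccccc2)C(C)(C)C)CC1(C)C | intermediate
29 | (4R)-4-(tert-butyldiphenylsilyloxy)-2,6,6-trimethylcyclohex-1-en-1-yl trifluoromethanesulfonate | CC1=C(OS(=O)(=O)C(F)(F)F)C(C)(C)C[C@H](O[Si](c2ccccc2)(c2ccccc2)C(C)(C)C)C1 | intermediate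
30 | (2E,4E)-5-[(4R)-4-(tert-butyldiphenylsilyloxy)-2,6,6-trimethylcyclohex-1-en-1-yl]-3-methylpenta-2,4-dien-1-ol | OC/C=C(C)/C=C/C1=C(C)C[C@@H](O[Si](c2ccccc2)(c2ccccc2)C(C)(C)C)CC1(C)C | intermediate
31 | [(2E,4E)-5-[(4R)-4-(tert-butyldiphenylsilyloxy)-2,6,6-trimethylcyclohex-1-en-1-yl]-3-methylpenta-2,4-dien-1-yl]triphenylphosphonium bromide | [Br-].c1ccccc1[P+](c1ccccc1)(c1ccccc1)C/C=C(C)/C=C/C1=C(C)C[C@@H](O[Si](c2ccccc2)(c2ccccc2)C(C)(C)C)CC1(C)C | intermediate
32 | ylide of phosphonium salt 31 | c1ccccc1P(c1ccccc1)(c1ccccc1)=C/C=C(C)/C=C/C1=C(C)C[C@@H](O[Si](c2ccccc2)(c2ccccc2)C(C)(C)C)CC1(C)C | intermediate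
33 | (3R,3'R,6'R)-3,3'-bis(tert-butyldiphenylsilyloxy)-β,ε-carotene | CC(C)(C)[Si](c1ccccc1)(c1ccccc1)O[C@@H]1CC(C)=C(/C=C/C(C)=C/C=C/C(C)=C/C=C/C=C(C)/C=C/C=C(C)/C=C/[C@H]2C(C)=C[C@H](O[Si](c3ccccc3)(c3ccccc3)C(C)(C)C)CC2(C)C)C(C)(C)C1 | intermediate
34 | (3R,3'R,6'R)-β,ε-carotene-3,3'-diol (lutein) | O[C@@H]1CC(C)=C(/C=C/C(C)=C/C=C/C(C)=C/C=C/C=C(C)/C=C/C=C(C)/C=C/[C@H]2C(C)=C[C@H](O)CC2(C)C)C(C)(C)C1 | intermediate
35 | (9Z,12Z,15Z)-octadeca-9,12,15-trienoic acid (α-linolenic acid) | CC/C=C\C/C=C\C/C=C\CCCCCCCC(=O)O | starting material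
36 | (3R,3'R,6'R)-β,ε-carotene-3,3'-diyl bis[(9Z,12Z,15Z)-octadeca-9,12,15-trienoate] | CC/C=C\C/C=C\C/C=C\CCCCCCCC(=O)O[C@@H]1CC(C)=C(/C=C/C(C)=C/C=C/C(C)=C/C=C/C=C(C)/C=C/C=C(C)/C=C/[C@H]2C(C)=C[C@H](OC(=O)CCCCCCC/C=C\C/C=C\C/C=C\CC)CC2(C)C)C(C)(C)C1 | target

**Step count**

Total: 19 steps. Longest linear sequence: 14 steps (steps 1–11, then 17–19); steps 12–16 form the ring β branch.

**Steps most likely to fail**

Step 6. The C5' cation may lose the proton from C6' or from its methyl group instead of H-4', the induction from C3' may be weaker than the chair model predicts, or the Lewis acid may ionise the silyl ether. The fallback sets out from 13 and comes back at 18, and it moves the ring closure to the conjugated ester stage. Lithiated 13 would be alkylated with 15 to ethyl (2E,6E,9R)-9-(tert-butyldiphenylsilyloxy)-3,7,11-trimethyl-5-(phenylsulfonyl)dodeca-2,6,11-trienoate F1. NaOEt would then expel sulfinate to give ethyl (2E,4E,6E,9R)-9-(tert-butyldiphenylsilyloxy)-3,7,11-trimethyldodeca-2,4,6,11-tetraenoate F2. This open-chain ester would be closed under kinetic protic conditions (85 % H3PO4 or SnCl4 with 2,6-dimethylphenol), in the manner of the pseudoionone-to-α-ionone cyclisation, to give 18. The same C1'–C6' bond forms, but on a substrate class for which kinetic formation of the α-type ring is the standard outcome and in which the sulfone no longer deactivates the attacking alkene.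

Step 7. The hindered, strongly basic sulfonyl carbanion may take a proton from the bromo ester, or add in conjugate fashion and close a three-membered ring, instead of displacing bromide. The fallback sets out from 14 and comes back at 18, and it reverses the polarity of the C7'–C8' union. Lithiated 14 would be oxidised with Me3SiOOSiMe3 (oxidative desulfonylation) to (1R,4R)-4-(tert-butyldiphenylsilyloxy)-2,6,6-trimethylcyclohex-2-ene-1-carbaldehyde F3. A Horner–Wadsworth–Emmons reaction of this aldehyde with the anion of triethyl (2E)-3-methyl-4-phosphonobut-2-enoate (LiN(SiMe3)2, THF, −78 °C, kept cold to protect C6') would give dienoate 18 directly and bypass step 8.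

Step 15. Transmetalation at the tetrasubstituted alkenylpalladium centre, flanked by the gem-dimethyl and methyl groups, may be slow enough for reduction of the triflate and loss of tin from the stannane to take over. The fallback sets out from 29 (with 24 in place of 25) and comes back at 30. Sonogashira coupling (PdCl2(PPh3)2, CuI, i-Pr2NH, DMF), which tolerates hindered alkenyl triflates well, would give (2E)-5-[(4R)-4-(tert-butyldiphenylsilyloxy)-2,6,6-trimethylcyclohex-1-en-1-yl]-3-methylpent-2-en-4-yn-1-ol F4. Alkoxide-directed trans-hydroalumination of its conjugated triple bond with LiAlH4 in THF would then give dienol 30.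

**Further compounds**

F1 | step 6 | ethyl (2E,6E,9R)-9-(tert-butyldiphenylsilyloxy)-3,7,11-trimethyl-5-(phenylsulfonyl)dodeca-2,6,11-trienoate | CCOC(=O)/C=C(\C)CC(/C=C(\C)C[C@H](O[Si](c1ccccc1)(c1ccccc1)C(C)(C)C)CC(C)=C)S(=O)(=O)c1ccccc1
F2 | step 6 | ethyl (2E,4E,6E,9R)-9-(tert-butyldiphenylsilyloxy)-3,7,11-trimethyldodeca-2,4,6,11-tetraenoate | CCOC(=O)/C=C(C)/C=C/C=C(\C)C[C@H](O[Si](c1ccccc1)(c1ccccc1)C(C)(C)C)CC(C)=C
F3 | step 7 | (1R,4R)-4-(tert-butyldiphenylsilyloxy)-2,6,6-trimethylcyclohex-2-ene-1-carbaldehyde | O=C[C@H]1C(C)=C[C@H](O[Si](c2ccccc2)(c2ccccc2)C(C)(C)C)CC1(C)C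
F4 | step 15 | (2E)-5-[(4R)-4-(tert-butyldiphenylsilyloxy)-2,6,6-trimethylcyclohex-1-en-1-yl]-3-methylpent-2-en-4-yn-1-ol | OC/C=C(C)/C#CC1=C(C)C[C@@H](O[Si](c2ccccc2)(c2ccccc2)C(C)(C)C)CC1(C)C
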